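**Retrosynthetic overview**
- The target is reached by global desilylation of a pentasilylated (2S)-flavanone. Rings A and B and the phenol ring are bought aromatic; ring C is the only ring made, and it is made last.
- Ring C is opened at C2–C3: C3 becomes a rhodium carbene generated from an aryl diazomethyl ketone, and C2 becomes the O–CH2 group of a benzyl aryl ether.
- Enabling feature: C2 of ring C is both benzylic to ring B and alpha to the ring oxygen O1. In the open precursor its C–H bonds are doubly activated and sit 1,6 to C3, while the 1,5 position is O1 itself, so the carbene can only close the six-membered pyranone.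
- The diazoketone comes from Mitsunobu etherification of bis-silylated phloroacetophenone with the ring B benzylic alcohol, followed by deacylative diazo transfer at the acetyl CH3 (the future C3).
- The (1R,2R)-threo side chain is set by an Evans syn-glycolate aldol between an aryloxyacetyl oxazolidinone (from methyl syringate) and 4-silyloxybenzaldehyde.

Key step: step 9

Assumption: the enantiomer of Rh2(BSP)4, dirhodium tetrakis[N-(phenylsulfonyl)prolinate], is chosen to favour the (2S) product in step 9; a model run settles the choice. Compounds 2 and 4 are taken as commercial.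

**Step 1**
Reactants: 1 methyl syringate; 2 (S)-4-benzyl-3-(chloroacetyl)oxazolidin-2-one
Product: 3 (S)-4-benzyl-3-{[2,6-dimethoxy-4-(methoxycarbonyl)phenoxy]acetyl}oxazolidin-2-one
Conditions: K2CO3, NaI (cat.), acetone, rt → 45 °C
Reagents that add atoms: none
Why: Williamson ether synthesis with in situ Finkelstein activation; the hindered, weakly basic syringate phenoxide should displace the alpha-halide of the imide by SN2 faster than it attacks the imide carbonyl.

**Step 2**
Reactants: 3 aryloxyacetyl oxazolidinone; 4 4-(tert-butyldimethylsilyloxy)benzaldehyde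
Product: 6 Evans syn-aldol adduct (2S,3R)-imide, via dibutylboron Z-enolate 5 (not isolated)
Conditions: Bu2BOTf, i-Pr2NEt, CH2Cl2, −78 → 0 °C; then 4, −78 → 0 °C; then pH 7 buffer, MeOH, H2O2, 0 °C
Reagents that add atoms: none
Why: Evans boron glycolate aldol; the Z-enolate reacts through a chair Zimmerman–Traxler transition state on the face away from the auxiliary benzyl group, which sets both side-chain centres as the syn (threo) pair with (2S,3R) configuration.

**Step 3**
Reactants: 6 syn-aldol adduct
Product: 7 methyl 4-{[(1R,2R)-1-[4-(tert-butyldimethylsilyloxy)phenyl]-1,3-dihydroxypropan-2-yl]oxy}-3,5-dimethoxybenzoate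
Conditions: NaBH4, THF/H2O, 0 °C → rt
Reagents that add atoms: none
Why: Reductive cleavage of the N-acyloxazolidinone by borohydride should release the primary alcohol and the auxiliary while leaving the electron-rich aromatic methyl ester and both stereocentres untouched.

**Step 4**
Reactants: 7 diol
Product: 8 methyl 4-{[(1R,2R)-1,3-bis(tert-butyldimethylsilyloxy)-1-[4-(tert-butyldimethylsilyloxy)phenyl]propan-2-yl]oxy}-3,5-dimethoxybenzoate
Conditions: TBSCl (excess), imidazole, DMF, rt
Reagents that add atoms: tert-butyldimethylsilyl chloride, CC(C)(C)[Si](C)(C)Cl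
Why: Standard silyl ether formation under Corey conditions on the primary and the secondary benzylic alcohol; any phenol freed in step 3 would be re-silylated here.

**Step 5**
Reactants: 8 tris-silyl ester
Product: 9 (4-{[(1R,2R)-1,3-bis(tert-butyldimethylsilyloxy)-1-[4-(tert-butyldimethylsilyloxy)phenyl]propan-2-yl]oxy}-3,5-dimethoxyphenyl)methanol
Conditions: i-Bu2AlH, CH2Cl2, −78 → 0 °C; Rochelle salt work-up
Reagents that add atoms: none
Why: Aluminium hydride reduction of the aryl ester to the benzylic alcohol, to which silyl ethers and aryl ethers are inert.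

**Step 6**
Reactants: 10 2',4',6'-trihydroxyacetophenone (dried)
Product: 11 2'-hydroxy-4',6'-bis(triisopropylsilyloxy)acetophenone
Conditions: TIPSCl (2.1 equiv), imidazole, DMF, 0 °C → rt
Reagents that add atoms: triisopropylsilyl chloride, CC(C)[Si](Cl)(C(C)C)C(C)C
Why: Regioselective silylation; the para hydroxyl and the one ortho hydroxyl not hydrogen-bonded to the ketone should react, and the chelated ortho hydroxyl should resist the bulky silyl chloride.

**Step 7**
Reactants: 9 ring B benzylic alcohol; 11 ring A phenol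
Product: 12 1-{2-[(4-{[(1R,2R)-1,3-bis(tert-butyldimethylsilyloxy)-1-[4-(tert-butyldimethylsilyloxy)phenyl]propan-2-yl]oxy}-3,5-dimethoxybenzyl)oxy]-4,6-bis(triisopropylsilyloxy)phenyl}ethan-1-one
Conditions: PPh3, DIAD, THF, 0 °C → rt
Reagents that add atoms: none
Why: Mitsunobu etherification of a primary benzylic alcohol with an acidic, chelated phenol under neutral conditions that should spare the aryl silyl ethers; no stereocentre is involved.

**Step 8**
Reactants: 12 methyl ketone
Product: 14 2-diazo-1-{2-[(4-{[(1R,2R)-1,3-bis(tert-butyldimethylsilyloxy)-1-[4-(tert-butyldimethylsilyloxy)phenyl]propan-2-yl]oxy}-3,5-dimethoxybenzyl)oxy]-4,6-bis(triisopropylsilyloxy)phenyl}ethan-1-one, via trifluoroacetyl diketone 13 (not isolated)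
Conditions: LiN(SiMe3)2, THF, −78 °C; CF3CO2CH2CF3, −78 °C; aq. HCl work-up; then p-ABSA, Et3N, H2O (1 equiv), MeCN, rt
Reagents that add atoms: 4-acetamidobenzenesulfonyl azide (p-ABSA), CC(=O)Nc1ccc(cc1)S(=O)(=O)N=[N+]=[N-] (the two diazo nitrogens of 14); 2,2,2-trifluoroethyl trifluoroacetate, FC(F)(F)COC(=O)C(F)(F)F (the CF3CO group of 13 only)
Why: Danheiser deacylative diazo transfer; the kinetic lithium enolate of the only enolisable position is C-trifluoroacetylated, and the activated 1,3-diketone takes up the diazo group from the sulfonyl azide with loss of the trifluoroacetyl group.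

**Step 9**
Reactants: 14 alpha-diazoketone
Product: 15 (2S)-2-(4-{[(1R,2R)-1,3-bis(tert-butyldimethylsilyloxy)-1-[4-(tert-butyldimethylsilyloxy)phenyl]propan-2-yl]oxy}-3,5-dimethoxyphenyl)-5,7-bis(triisopropylsilyloxy)chroman-4-one
Conditions: Rh2(BSP)4 (2 mol %, antipode chosen for the (2S)-flavanone), CH2Cl2, slow addition of 14 at high dilution, 0 °C → rt
Reagents that add atoms: none
Why: The dirhodium tetracarboxylate expels N2 from 14 to give an electrophilic rhodium-bound acyl carbene at the future C3, which inserts into one benzylic O–CH2 hydrogen through a concerted, hydride-transfer-like three-centre transition state and so forms the C3–C2 bond. The closest known reaction type is the chiral dirhodium carboxylate-catalysed intramolecular C–H insertion of 2-alkoxyphenyl diazoketones to chroman-4-ones. Ring C closes as a six-membered ring by 1,6-insertion, because the 1,5 position is the ether oxygen O1 and offers no C–H bond. The new C2 stereocentre is set by the chiral prolinate ligands of the catalyst, which distinguish the two benzylic hydrogens; the remote (1R,2R) centres are too far to interfere, and they make any C2 epimer a separable diastereomer. The step needs site selectivity for C–H insertion over oxonium ylide formation at O1 followed by a 1,2-benzyl shift, and this should be secured by the low basicity of an aryl ether oxygen conjugated to the acyl-bearing ring A together with the double activation (alpha-oxygen, electron-rich benzylic) of the C2–H bonds. It also needs the second ortho oxygen to stay out of the reaction, which the triisopropylsilyl ether secures by having no C–H alpha to oxygen and a shielded, non-nucleophilic oxygen.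

**Step 10**
Reactants: 15 pentasilylated flavanone
Product: 16 (2S)-5,7-dihydroxy-2-(4-{[(1R,2R)-1,3-dihydroxy-1-(4-hydroxyphenyl)propan-2-yl]oxy}-3,5-dimethoxyphenyl)chroman-4-one (CNP0263993.1)
Conditions: Bu4NF, AcOH (1:1, excess), THF, 0 °C → rt
Reagents that add atoms: none
Why: Fluoride-mediated global desilylation, buffered with acetic acid so that no free phenoxide can open ring C by retro-oxa-Michael reaction (which would scramble C2) or form a quinone methide at the benzylic carbinol; no stereocentre is touched.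

**Compound list**
1 | methyl syringate (methyl 4-hydroxy-3,5-dimethoxybenzoate) | COC(=O)c1cc(OC)c(O)c(OC)c1 | starting material
2 | (S)-4-benzyl-3-(chloroacetyl)oxazolidin-2-one | O=C(CCl)N1C(=O)OC[C@@H]1Cc1ccccc1 | starting material
3 | (S)-4-benzyl-3-{[2,6-dimethoxy-4-(methoxycarbonyl)phenoxy]acetyl}oxazolidin-2-one | COc1cc(C(=O)OC)cc(OC)c1OCC(=O)N1C(=O)OC[C@@H]1Cc1ccccc1 | intermediate
4 | 4-(tert-butyldimethylsilyloxy)benzaldehyde | O=Cc1ccc(O[Si](C)(C)C(C)(C)C)cc1 | starting material
5 | dibutylboron Z-enolate of 3 | COc1cc(C(=O)OC)cc(OC)c1O/C=C(\OB(CCCC)CCCC)N1C(=O)OC[C@@H]1Cc1ccccc1 | intermediate (not isolated)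
6 | (S)-4-benzyl-3-[(2S,3R)-3-[4-(tert-butyldimethylsilyloxy)phenyl]-2-[2,6-dimethoxy-4-(methoxycarbonyl)phenoxy]-3-hydroxypropanoyl]oxazolidin-2-one | COc1cc(C(=O)OC)cc(OC)c1O[C@H](C(=O)N1C(=O)OC[C@@H]1Cc1ccccc1)[C@H](O)c1ccc(O[Si](C)(C)C(C)(C)C)cc1 | intermediate
7 | methyl 4-{[(1R,2R)-1-[4-(tert-butyldimethylsilyloxy)phenyl]-1,3-dihydroxypropan-2-yl]oxy}-3,5-dimethoxybenzoate | COc1cc(C(=O)OC)cc(OC)c1O[C@H](CO)[C@H](O)c1ccc(O[Si](C)(C)C(C)(C)C)cc1 | intermediate
8 | methyl 4-{[(1R,2R)-1,3-bis(tert-butyldimethylsilyloxy)-1-[4-(tert-butyldimethylsilyloxy)phenyl]propan-2-yl]oxy}-3,5-dimethoxybenzoate | COc1cc(C(=O)OC)cc(OC)c1O[C@H](CO[Si](C)(C)C(C)(C)C)[C@H](O[Si](C)(C)C(C)(C)C)c1ccc(O[Si](C)(C)C(C)(C)C)cc1 | intermediate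
9 | (4-{[(1R,2R)-1,3-bis(tert-butyldimethylsilyloxy)-1-[4-(tert-butyldimethylsilyloxy)phenyl]propan-2-yl]oxy}-3,5-dimethoxyphenyl)methanol | COc1cc(CO)cc(OC)c1O[C@H](CO[Si](C)(C)C(C)(C)C)[C@H](O[Si](C)(C)C(C)(C)C)c1ccc(O[Si](C)(C)C(C)(C)C)cc1 | intermediate
10 | 2',4',6'-trihydroxyacetophenone | CC(=O)c1c(O)cc(O)cc1O | starting material
11 | 2'-hydroxy-4',6'-bis(triisopropylsilyloxy)acetophenone | CC(=O)c1c(O)cc(O[Si](C(C)C)(C(C)C)C(C)C)cc1O[Si](C(C)C)(C(C)C)C(C)C | intermediate
12 | benzyl aryl ether methyl ketone (full name in step 7) | COc1cc(COc2cc(O[Si](C(C)C)(C(C)C)C(C)C)cc(O[Si](C(C)C)(C(C)C)C(C)C)c2C(C)=O)cc(OC)c1O[C@H](CO[Si](C)(C)C(C)(C)C)[C@H](O[Si](C)(C)C(C)(C)C)c1ccc(O[Si](C)(C)C(C)(C)C)cc1 | intermediate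
13 | 4,4,4-trifluoro-1-aryl-butane-1,3-dione derived from 12 | COc1cc(COc2cc(O[Si](C(C)C)(C(C)C)C(C)C)cc(O[Si](C(C)C)(C(C)C)C(C)C)c2C(=O)CC(=O)C(F)(F)F)cc(OC)c1O[C@H](CO[Si](C)(C)C(C)(C)C)[C@H](O[Si](C)(C)C(C)(C)C)c1ccc(O[Si](C)(C)C(C)(C)C)cc1 | intermediate (not isolated)
14 | alpha-diazoketone (full name in step 8) | COc1cc(COc2cc(O[Si](C(C)C)(C(C)C)C(C)C)cc(O[Si](C(C)C)(C(C)C)C(C)C)c2C(=O)C=[N+]=[N-])cc(OC)c1O[C@H](CO[Si](C)(C)C(C)(C)C)[C@H](O[Si](C)(C)C(C)(C)C)c1ccc(O[Si](C)(C)C(C)(C)C)cc1 | intermediate
15 | pentasilylated (2S)-flavanone (full name in step 9) | COc1cc([C@@H]2CC(=O)c3c(O[Si](C(C)C)(C(C)C)C(C)C)cc(O[Si](C(C)C)(C(C)C)C(C)C)cc3O2)cc(OC)c1O[C@H](CO[Si](C)(C)C(C)(C)C)[C@H](O[Si](C)(C)C(C)(C)C)c1ccc(O[Si](C)(C)C(C)(C)C)cc1 | intermediate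
16 | (2S)-5,7-dihydroxy-2-(4-{[(1R,2R)-1,3-dihydroxy-1-(4-hydroxyphenyl)propan-2-yl]oxy}-3,5-dimethoxyphenyl)chroman-4-one | COc1cc([C@@H]2CC(=O)c3c(O)cc(O)cc3O2)cc(OC)c1O[C@H](CO)[C@H](O)c1ccc(O)cc1 | target

**Step count**
Total: 10 steps. Longest linear sequence: 9 steps (steps 1–5 and 7–10); the ring A branch is step 6.

**Steps most likely to fail, with fallbacks**

Step 9. The carbene may be captured by the lone pair of O1 to give an oxonium ylide whose benzyl group shifts 1,2, contracting the ring to a coumaranone skeleton. Alternatively, the catalyst may discriminate poorly between the two benzylic hydrogens, giving poor selectivity at C2. The fallback leaves carbene chemistry and sets out from 9 and 11. Alcohol 9 is oxidised with MnO2 in CH2Cl2 to the ring B aldehyde F1. F1 is condensed with ketone 11 by pyrrolidine in MeCN at 50 °C (Kabbe-type aldol condensation), which passes through the 2'-hydroxychalcone F2. F2 closes under the same conditions by oxa-Michael addition to a mixture of 15 and its (2R)-epimer F3. Because the side chain is enantiopure, the two are diastereomers and should be separable by chromatography; F3 can be re-equilibrated through F2 under the same amine conditions. The fallback returns to the route at 15.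

Step 8. In the lithium enolate, the ortho triisopropylsilyl group may migrate from the phenolic oxygen to the enolate oxygen, or C-trifluoroacetylation of the hindered enolate may stay incomplete. The fallback avoids the lithium enolate and sets out from 12. Soft enolisation with Me3SiOTf and Et3N in CH2Cl2 at 0 °C should give the trimethylsilyl enol ether F4. Bromination with NBS in THF at −78 °C should give the alpha-bromoketone F5. Treatment of F5 with N,N'-ditosylhydrazine and DBU in THF at 0 °C (Fukuyama diazo synthesis) should give the diazoketone, returning to the route at 14.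

Step 1. Phenoxide or carbonate may attack the exocyclic imide carbonyl of 2 and cleave the acyl–nitrogen bond, so that the auxiliary is lost instead of the halide being displaced. The fallback builds the imide after the ether and sets out from 1. Alkylation with tert-butyl bromoacetate (K2CO3, acetone) should give the tert-butyl aryloxyacetate F6. Cleavage with CF3CO2H in CH2Cl2 should give the aryloxyacetic acid F7. Activation with pivaloyl chloride and Et3N in THF at −20 °C should give the mixed pivalic anhydride F8, which is acylated in the same flask onto (S)-4-benzyloxazolidin-2-one in the presence of LiCl, returning to the route at 3.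

**Further compounds**
F1 | step 9 | 4-{[(1R,2R)-1,3-bis(tert-butyldimethylsilyloxy)-1-[4-(tert-butyldimethylsilyloxy)phenyl]propan-2-yl]oxy}-3,5-dimethoxybenzaldehyde | COc1cc(C=O)cc(OC)c1O[C@H](CO[Si](C)(C)C(C)(C)C)[C@H](O[Si](C)(C)C(C)(C)C)c1ccc(O[Si](C)(C)C(C)(C)C)cc1
F2 | step 9 | (E)-2'-hydroxy-4',6'-bis(triisopropylsilyloxy)chalcone carrying the silylated side chain on ring B | COc1cc(/C=C/C(=O)c2c(O)cc(O[Si](C(C)C)(C(C)C)C(C)C)cc2O[Si](C(C)C)(C(C)C)C(C)C)cc(OC)c1O[C@H](CO[Si](C)(C)C(C)(C)C)[C@H](O[Si](C)(C)C(C)(C)C)c1ccc(O[Si](C)(C)C(C)(C)C)cc1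
F3 | step 9 | (2R)-epimer of 15 | COc1cc([C@H]2CC(=O)c3c(O[Si](C(C)C)(C(C)C)C(C)C)cc(O[Si](C(C)C)(C(C)C)C(C)C)cc3O2)cc(OC)c1O[C@H](CO[Si](C)(C)C(C)(C)C)[C@H](O[Si](C)(C)C(C)(C)C)c1ccc(O[Si](C)(C)C(C)(C)C)cc1
F4 | step 8 | trimethylsilyl enol ether of 12 | COc1cc(COc2cc(O[Si](C(C)C)(C(C)C)C(C)C)cc(O[Si](C(C)C)(C(C)C)C(C)C)c2C(=C)O[Si](C)(C)C)cc(OC)c1O[C@H](CO[Si](C)(C)C(C)(C)C)[C@H](O[Si](C)(C)C(C)(C)C)c1ccc(O[Si](C)(C)C(C)(C)C)cc1
F5 | step 8 | alpha-bromoketone of 12 | COc1cc(COc2cc(O[Si](C(C)C)(C(C)C)C(C)C)cc(O[Si](C(C)C)(C(C)C)C(C)C)c2C(=O)CBr)cc(OC)c1O[C@H](CO[Si](C)(C)C(C)(C)C)[C@H](O[Si](C)(C)C(C)(C)C)c1ccc(O[Si](C)(C)C(C)(C)C)cc1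
F6 | step 1 | methyl 4-(2-tert-butoxy-2-oxoethoxy)-3,5-dimethoxybenzoate | COc1cc(C(=O)OC)cc(OC)c1OCC(=O)OC(C)(C)C
F7 | step 1 | [2,6-dimethoxy-4-(methoxycarbonyl)phenoxy]acetic acid | COc1cc(C(=O)OC)cc(OC)c1OCC(=O)O
F8 | step 1 | mixed pivalic anhydride of F7 | COc1cc(C(=O)OC)cc(OC)c1OCC(=O)OC(=O)C(C)(C)C
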